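**Plan**

- Retrosynthesis: the two tigloyl ester C–O bonds (at C4 and C7) and the C4–O and C6–O bonds are cut first, leaving (5S)-2-(benzyloxymethyl)-5-isopropylcyclohex-2-enone. That ring is cut at C5–C6 and C2=C3, and the acyclic keto ester at C2–C7.
- Enabling feature: in the ring C1(=O)–C2(=C3H)–C4–C5(iPr)–C6, atoms C3–C4–C5 with the isopropyl group are 4-methylpent-2-enal and C6–C1–C2–C7H2O is a γ-oxygenated acetoacetate. The C1 ketone is therefore 1,5 to C3, and one Michael bond plus one aldol condensation build the whole enone ring.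
- Forward order: C2–C7 by dianion alkylation; the single ring by a one-pot Michael/aldol condensation/decarboxylation; then C6–O (Rubottom), C4–O (vinylogous Rubottom), debenzylation, double Mitsunobu esterification, desilylation.
- Stereochemistry: C5 comes from the prolinol silyl ether catalyst; the C6 and C4 oxygens enter anti to the C5 isopropyl group; C4 is then inverted to the required 4,5-cis arrangement in the Mitsunobu step.

Key step: step 2

Remarks on the chemistry:
- The locants C1–C7 defined above are used for every ring compound, also where systematic numbering would differ.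
- The (R)-catalyst is specified because the usual shielding model for the E-iminium ion of a diarylprolinol silyl ether puts the keto ester on the face of C5 that leads to the 5S enone. The (S)-catalyst would give the antipodal series.
- Compounds 1, 2, 5 and 17 are taken as purchased. Dimethyldioxirane is used as its acetone solution.

**Step 1**
Reactants: 1 tert-butyl acetoacetate; 2 benzyl chloromethyl ether
Product: 4 tert-butyl 5-(benzyloxy)-3-oxopentanoate, via dilithium dianion 3 (not isolated)
Conditions: LiN(iPr)2 (2.1 equiv), THF, −78 → 0 °C; 2, −78 → −20 °C; aq. NH4Cl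
Reagents that add atoms: none
Why: Acetoacetate dianion alkylation: the second deprotonation places the more reactive carbanion on the terminal methyl carbon, which alone displaces chloride from the chloromethyl ether (SN2) and forms the C2–C7 bond.

**Step 2**
Reactants: 4 tert-butyl 5-(benzyloxy)-3-oxopentanoate; 5 (E)-4-methylpent-2-enal
Product: 8 (5S)-2-[(benzyloxy)methyl]-5-(propan-2-yl)cyclohex-2-en-1-one, via Michael adduct 6 (not isolated), via keto aldehyde 7 (not isolated)
Conditions: (R)-2-{bis[3,5-bis(trifluoromethyl)phenyl][(trimethylsilyl)oxy]methyl}pyrrolidine (10 mol%), toluene, rt; then p-TsOH·H2O (20 mol%), toluene, 80 °C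
Reagents that add atoms: none
Why: The secondary amine condenses with 5 to an E-iminium ion whose diaryl(silyloxy)methyl group shields one face, so the enol of 4 adds through its doubly activated carbon (future C6) to the open face of C5 and sets the 5S centre under catalyst control (asymmetric organocatalytic Michael addition of a β-keto ester to an enal). After enamine hydrolysis the adduct 6, largely present as its cyclic hemiacetal, meets the acid, which cleaves the tert-butyl ester, lets the β-keto acid decarboxylate to 7 and enolises the ketone toward C2. Aldol addition of that enol to the C3 aldehyde closes the six-membered ring in a 6-(enolendo)-exo-trig mode and dehydration gives the C2=C3 enone; the sequence is the known one-pot Michael/aldol condensation/decarboxylation route to 5-substituted cyclohex-2-enones. Ring-closure regiochemistry is secured because the only other enol (toward C6) could only form a four-membered ring, and C5, lying β to both carbonyl groups, cannot epimerise by enolisation. The step needs enantioface selection (choice of catalyst enantiomer) and survival of the β-benzyloxy ketone, which is favoured by keeping the acid catalytic, the solvent non-nucleophilic and the temperature at 80 °C or below.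

**Step 3**
Reactants: 8 (5S)-2-[(benzyloxy)methyl]-5-(propan-2-yl)cyclohex-2-en-1-one
Product: 9 (5R)-2-[(benzyloxy)methyl]-5-(propan-2-yl)-1-(trimethylsilyloxy)cyclohexa-1(6),2-diene
Conditions: LiN(iPr)2 (1.15 equiv), Me3SiCl (1.5 equiv), THF, −78 °C; pentane/aq. NaHCO3 work-up
Reagents that add atoms: chlorotrimethylsilane, C[Si](C)(C)Cl
Why: Kinetic deprotonation of the enone by the hindered amide takes place at the α′-methylene C6 and not at the vinylogous C4, and O-silylation traps the cross-conjugated dienolate as its silyl enol ether without touching C5.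

**Step 4**
Reactants: 9 (5R)-2-[(benzyloxy)methyl]-5-(propan-2-yl)-1-(trimethylsilyloxy)cyclohexa-1(6),2-diene
Product: 11 (5R,6R)-2-[(benzyloxy)methyl]-6-hydroxy-5-(propan-2-yl)cyclohex-2-en-1-one, via trimethylsilyloxy enone 10 (not isolated)
Conditions: mCPBA (1.1 equiv), NaHCO3, CH2Cl2, −20 → 0 °C; then aq. citric acid, THF, 0 °C
Reagents that add atoms: 3-chloroperoxybenzoic acid, OOC(=O)c1cccc(Cl)c1
Why: Rubottom oxidation: the peracid epoxidises the electron-rich C1=C6 enol ether bond on the face opposite the adjacent C5 isopropyl group, the silyloxy oxirane opens with 1,4-silyl shift to 10, and mild acid frees the C6 hydroxyl trans to isopropyl.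

**Step 5**
Reactants: 11 (5R,6R)-2-[(benzyloxy)methyl]-6-hydroxy-5-(propan-2-yl)cyclohex-2-en-1-one
Product: 13 (5S,6R)-2-[(benzyloxy)methyl]-1,6-bis[(tert-butyldimethylsilyl)oxy]-5-(propan-2-yl)cyclohexa-1,3-diene, via mono-silyl enone 12 (not isolated)
Conditions: t-BuMe2SiOTf (2.5 equiv), Et3N (4 equiv), CH2Cl2, −78 °C → rt; used crude
Reagents that add atoms: tert-butyldimethylsilyl trifluoromethanesulfonate, CC(C)(C)[Si](C)(C)OS(=O)(=O)C(F)(F)F
Why: The silyl triflate first caps the C6 hydroxyl and then, by soft enolisation of the O-silylated enone with Et3N, removes a C4 proton to give the through-conjugated dienol silyl ether; enolisation toward C6 is disfavoured because it needs the C6–H bond axial, which forces the bulky C6 silyloxy group into allylic strain with the silylated carbonyl oxygen, and it would create a tetrasubstituted enediol ether next to isopropyl.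

**Step 6**
Reactants: 13 (5S,6R)-2-[(benzyloxy)methyl]-1,6-bis[(tert-butyldimethylsilyl)oxy]-5-(propan-2-yl)cyclohexa-1,3-diene
Product: 15 (4R,5S,6R)-2-[(benzyloxy)methyl]-6-[(tert-butyldimethylsilyl)oxy]-4-hydroxy-5-(propan-2-yl)cyclohex-2-en-1-one, via vinyl epoxide 14 (not isolated)
Conditions: dimethyldioxirane (1.1 equiv, acetone), CH2Cl2, −78 → −30 °C; then AcOH/H2O/THF, 0 °C
Reagents that add atoms: dimethyldioxirane, CC1(C)OO1
Why: Vinylogous Rubottom oxidation: the dioxirane epoxidises the distal C3=C4 bond (largest HOMO coefficient at C4) anti to the neighbouring C5 isopropyl group, and acid-assisted opening of the silyloxy vinyl epoxide with hydrolysis of the enol silyl ether returns the enone carrying the new C4 hydroxyl trans to isopropyl.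

**Step 7**
Reactants: 15 (4R,5S,6R)-2-[(benzyloxy)methyl]-6-[(tert-butyldimethylsilyl)oxy]-4-hydroxy-5-(propan-2-yl)cyclohex-2-en-1-one
Product: 16 (4R,5S,6R)-6-[(tert-butyldimethylsilyl)oxy]-4-hydroxy-2-(hydroxymethyl)-5-(propan-2-yl)cyclohex-2-en-1-one
Conditions: BCl3 (3 equiv), C6HMe5 (4 equiv), CH2Cl2, −78 °C; MeOH quench
Reagents that add atoms: none
Why: Lewis-acid debenzylation: BCl3 ionises the benzyl C–O bond at low temperature and pentamethylbenzene traps the benzyl cation by Friedel–Crafts alkylation, conditions that spare the enone, the secondary silyl ether and the electron-poor allylic C4 carbinol.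

**Step 8**
Reactants: 16 (4R,5S,6R)-6-[(tert-butyldimethylsilyl)oxy]-4-hydroxy-2-(hydroxymethyl)-5-(propan-2-yl)cyclohex-2-en-1-one; 17 tiglic acid [(E)-2-methylbut-2-enoic acid]
Product: 19 (4S,5S,6R)-6-[(tert-butyldimethylsilyl)oxy]-5-(propan-2-yl)-4-(tigloyloxy)-2-[(tigloyloxy)methyl]cyclohex-2-en-1-one, via C7 mono-tiglate 18 (not isolated)
Conditions: 17 (3 equiv), PPh3 (3 equiv), DIAD (3 equiv), toluene, 0 °C → rt
Reagents that add atoms: none
Why: Double Mitsunobu esterification: both hydroxyls are activated as alkoxyphosphonium ions and displaced by tiglate in SN2 fashion, first at primary C7 and then at C4 with inversion, which turns the 4,5-trans carbinol into the 4,5-cis ester; ionisation at C4 is disfavoured because it is γ to the enone carbonyl, and SN2′ attack would have to occur at the fully substituted C2.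

**Step 9**
Reactants: 19 (4S,5S,6R)-6-[(tert-butyldimethylsilyl)oxy]-5-(propan-2-yl)-4-(tigloyloxy)-2-[(tigloyloxy)methyl]cyclohex-2-en-1-one
Product: 20 (4S,5R,6R)-6-hydroxy-5-(propan-2-yl)-4-(tigloyloxy)-2-[(tigloyloxy)methyl]cyclohex-2-en-1-one
Conditions: HF·pyridine, pyridine, THF, 0 °C → rt
Reagents that add atoms: none
Why: Fluoride-mediated desilylation under buffered acidic conditions cleaves only the Si–O bond; the absence of base avoids ester cleavage, acyl migration and elimination of the γ-acyloxy group, and the C6 hydroxyl is trans to the C4 ester.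

**Compound list** (tigloyl = (E)-2-methylbut-2-enoyl)

1 | tert-butyl acetoacetate | CC(=O)CC(=O)OC(C)(C)C | starting material
2 | benzyl chloromethyl ether | ClCOCc1ccccc1 | starting material
3 | dilithium dianion (bis-enolate) of tert-butyl acetoacetate | [Li+].[Li+].C=C([O-])C=C([O-])OC(C)(C)C | intermediate
4 | tert-butyl 5-(benzyloxy)-3-oxopentanoate | O=C(CC(=O)CCOCc1ccccc1)OC(C)(C)C | intermediate
5 | (E)-4-methylpent-2-enal | CC(C)/C=C/C=O | starting material
6 | tert-butyl (3R)-2-[3-(benzyloxy)propanoyl]-5-oxo-3-(propan-2-yl)pentanoate (C2 epimers) | O=CC[C@H](C(C)C)C(C(=O)OC(C)(C)C)C(=O)CCOCc1ccccc1 | intermediate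
7 | (3S)-7-(benzyloxy)-5-oxo-3-(propan-2-yl)heptanal | O=CC[C@H](C(C)C)CC(=O)CCOCc1ccccc1 | intermediate
8 | (5S)-2-[(benzyloxy)methyl]-5-(propan-2-yl)cyclohex-2-en-1-one | c1ccccc1COCC2=CC[C@H](C(C)C)CC2=O | intermediate
9 | (5R)-2-[(benzyloxy)methyl]-5-(propan-2-yl)-1-(trimethylsilyloxy)cyclohexa-1(6),2-diene (double bonds C1=C6 and C2=C3) | c1ccccc1COCC2=CC[C@H](C(C)C)C=C2O[Si](C)(C)C | intermediate
10 | (5R,6R)-2-[(benzyloxy)methyl]-5-(propan-2-yl)-6-(trimethylsilyloxy)cyclohex-2-en-1-one | c1ccccc1COCC2=CC[C@H](C(C)C)[C@@H](O[Si](C)(C)C)C2=O | intermediate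
11 | (5R,6R)-2-[(benzyloxy)methyl]-6-hydroxy-5-(propan-2-yl)cyclohex-2-en-1-one (6-OH trans to 5-isopropyl) | c1ccccc1COCC2=CC[C@H](C(C)C)[C@@H](O)C2=O | intermediate
12 | (5R,6R)-2-[(benzyloxy)methyl]-6-[(tert-butyldimethylsilyl)oxy]-5-(propan-2-yl)cyclohex-2-en-1-one | c1ccccc1COCC2=CC[C@H](C(C)C)[C@@H](O[Si](C)(C)C(C)(C)C)C2=O | intermediate
13 | (5S,6R)-2-[(benzyloxy)methyl]-1,6-bis[(tert-butyldimethylsilyl)oxy]-5-(propan-2-yl)cyclohexa-1,3-diene | C1=C[C@H](C(C)C)[C@@H](O[Si](C)(C)C(C)(C)C)C(O[Si](C)(C)C(C)(C)C)=C1COCc1ccccc1 | intermediate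
14 | 3,4-epoxide of 13, oxirane oxygen on the face opposite the C5 isopropyl group (cis to the C6 silyloxy group) | [C@H]1(O2)[C@@H]2[C@H](C(C)C)[C@@H](O[Si](C)(C)C(C)(C)C)C(O[Si](C)(C)C(C)(C)C)=C1COCc1ccccc1 | intermediate
15 | (4R,5S,6R)-2-[(benzyloxy)methyl]-6-[(tert-butyldimethylsilyl)oxy]-4-hydroxy-5-(propan-2-yl)cyclohex-2-en-1-one (4-OH trans to 5-isopropyl) | c1ccccc1COCC2=C[C@@H](O)[C@H](C(C)C)[C@@H](O[Si](C)(C)C(C)(C)C)C2=O | intermediate
16 | (4R,5S,6R)-6-[(tert-butyldimethylsilyl)oxy]-4-hydroxy-2-(hydroxymethyl)-5-(propan-2-yl)cyclohex-2-en-1-one | OCC1=C[C@@H](O)[C@H](C(C)C)[C@@H](O[Si](C)(C)C(C)(C)C)C1=O | intermediate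
17 | tiglic acid, (E)-2-methylbut-2-enoic acid | C/C=C(\C)C(=O)O | starting material
18 | (4R,5S,6R)-6-[(tert-butyldimethylsilyl)oxy]-4-hydroxy-5-(propan-2-yl)-2-[(tigloyloxy)methyl]cyclohex-2-en-1-one | C/C=C(\C)C(=O)OCC1=C[C@@H](O)[C@H](C(C)C)[C@@H](O[Si](C)(C)C(C)(C)C)C1=O | intermediate
19 | (4S,5S,6R)-6-[(tert-butyldimethylsilyl)oxy]-5-(propan-2-yl)-4-(tigloyloxy)-2-[(tigloyloxy)methyl]cyclohex-2-en-1-one (4-O cis to 5-isopropyl) | C/C=C(\C)C(=O)OCC1=C[C@H](OC(=O)/C(C)=C/C)[C@H](C(C)C)[C@@H](O[Si](C)(C)C(C)(C)C)C1=O | intermediate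
20 | (4S,5R,6R)-6-hydroxy-5-(propan-2-yl)-4-(tigloyloxy)-2-[(tigloyloxy)methyl]cyclohex-2-en-1-one | C/C=C(\C)C(=O)OCC1=C[C@H](OC(=O)/C(C)=C/C)[C@H](C(C)C)[C@@H](O)C1=O | target

**Step count**

Total: 9 steps. Longest linear sequence: 9 steps (1 → 20); compounds 2, 5 and 17 are purchased.

**Steps most likely to fail**

1. Step 5 (and with it step 6). Enolisation of the O-silylated enone may take place toward C6 instead of C4, giving the enediol bis-silyl ether instead of the through-conjugated dienol ether, so that no oxygen reaches C4.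
Fallback: this sets out from 11 and avoids any dienol ether. Mono-silylation of 11 (t-BuMe2SiOTf 1.1 equiv, 2,6-lutidine, CH2Cl2, −78 °C) gives 12, now isolated. Direct γ-C–H oxidation of the enone (Pd(OH)2/C, t-BuOOH, K2CO3, CH2Cl2) should give (5R,6R)-2-[(benzyloxy)methyl]-6-[(tert-butyldimethylsilyl)oxy]-5-(propan-2-yl)cyclohex-2-ene-1,4-dione F1. Luche reduction (NaBH4, CeCl3·7H2O, MeOH, −78 °C) is expected at the C4 carbonyl, since C1 is flanked by the C2 substituent and the C6 silyloxy group, with hydride entering anti to isopropyl; this would give the 4,5-cis alcohol (4S,5S,6R)-2-[(benzyloxy)methyl]-6-[(tert-butyldimethylsilyl)oxy]-4-hydroxy-5-(propan-2-yl)cyclohex-2-en-1-one F2. Debenzylation as in step 7 gives (4S,5S,6R)-6-[(tert-butyldimethylsilyl)oxy]-4-hydroxy-2-(hydroxymethyl)-5-(propan-2-yl)cyclohex-2-en-1-one F3. Double Steglich esterification with 17 (N-(3-dimethylaminopropyl)-N′-ethylcarbodiimide hydrochloride, 4-(dimethylamino)pyridine, CH2Cl2) acylates both hydroxyls with retention and returns to the route at 19; no inversion is then needed.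

2. Step 2. Under the acidic condensation the β-benzyloxy ketone may lose benzyl alcohol by β-elimination before ring closure, or the product may lose it through its dienol with aromatisation to a phenol; conversion in the Michael stage with the γ-substituted keto ester may also be slow.
Fallback: this sets out from 1 and 5 and keeps the same two ring-forming bonds, but brings in C7 afterwards. The same amine-catalysed Michael addition of 1 to 5 gives tert-butyl (3R)-2-acetyl-5-oxo-3-(propan-2-yl)pentanoate F4 (not isolated), and acid-promoted decarboxylation and aldol condensation gives (5S)-5-(propan-2-yl)cyclohex-2-en-1-one F5. Morita–Baylis–Hillman hydroxymethylation (aq. CH2O, 4-(dimethylamino)pyridine cat., THF/H2O, rt) gives (5S)-2-(hydroxymethyl)-5-(propan-2-yl)cyclohex-2-en-1-one F6. Acid-catalysed benzylation (benzyl 2,2,2-trichloroacetimidate, TfOH cat., CH2Cl2/cyclohexane, 0 °C) returns to the route at 8.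

3. Step 8. Substitution at the C4 alkoxyphosphonium ion has to occur on the face syn to the neighbouring isopropyl group and may be slow, which would allow elimination to a dienone (and aromatisation) or stop the reaction at the mono-ester.
Fallback: this sets out from 16 and inverts C4 by oxidation and reduction instead of substitution. Selective Steglich esterification of the primary hydroxyl with 17 (1.05 equiv, carbodiimide, 4-(dimethylamino)pyridine cat., CH2Cl2, −20 °C) gives 18, now isolated. Dess–Martin periodinane oxidises C4 to (5R,6R)-6-[(tert-butyldimethylsilyl)oxy]-5-(propan-2-yl)-2-[(tigloyloxy)methyl]cyclohex-2-ene-1,4-dione F7. Luche reduction (NaBH4, CeCl3·7H2O, MeOH, −78 °C), with hydride anti to isopropyl, should give (4S,5S,6R)-6-[(tert-butyldimethylsilyl)oxy]-4-hydroxy-5-(propan-2-yl)-2-[(tigloyloxy)methyl]cyclohex-2-en-1-one F8. Yamaguchi esterification with 17 (2,4,6-trichlorobenzoyl chloride, Et3N, 4-(dimethylamino)pyridine, toluene) returns to the route at 19.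

**Further compounds**

F1 | step 5 | (5R,6R)-2-[(benzyloxy)methyl]-6-[(tert-butyldimethylsilyl)oxy]-5-(propan-2-yl)cyclohex-2-ene-1,4-dione | c1ccccc1COCC2=CC(=O)[C@H](C(C)C)[C@@H](O[Si](C)(C)C(C)(C)C)C2=O
F2 | step 5 | (4S,5S,6R)-2-[(benzyloxy)methyl]-6-[(tert-butyldimethylsilyl)oxy]-4-hydroxy-5-(propan-2-yl)cyclohex-2-en-1-one | c1ccccc1COCC2=C[C@H](O)[C@H](C(C)C)[C@@H](O[Si](C)(C)C(C)(C)C)C2=O
F3 | step 5 | (4S,5S,6R)-6-[(tert-butyldimethylsilyl)oxy]-4-hydroxy-2-(hydroxymethyl)-5-(propan-2-yl)cyclohex-2-en-1-one | OCC1=C[C@H](O)[C@H](C(C)C)[C@@H](O[Si](C)(C)C(C)(C)C)C1=O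
F4 | step 2 | tert-butyl (3R)-2-acetyl-5-oxo-3-(propan-2-yl)pentanoate | O=CC[C@H](C(C)C)C(C(C)=O)C(=O)OC(C)(C)C
F5 | step 2 | (5S)-5-(propan-2-yl)cyclohex-2-en-1-one | C1=CC[C@H](C(C)C)CC1=O
F6 | step 2 | (5S)-2-(hydroxymethyl)-5-(propan-2-yl)cyclohex-2-en-1-one | OCC1=CC[C@H](C(C)C)CC1=O
F7 | step 8 | (5R,6R)-6-[(tert-butyldimethylsilyl)oxy]-5-(propan-2-yl)-2-[(tigloyloxy)methyl]cyclohex-2-ene-1,4-dione | C/C=C(\C)C(=O)OCC1=CC(=O)[C@H](C(C)C)[C@@H](O[Si](C)(C)C(C)(C)C)C1=O
F8 | step 8 | (4S,5S,6R)-6-[(tert-butyldimethylsilyl)oxy]-4-hydroxy-5-(propan-2-yl)-2-[(tigloyloxy)methyl]cyclohex-2-en-1-one | C/C=C(\C)C(=O)OCC1=C[C@H](O)[C@H](C(C)C)[C@@H](O[Si](C)(C)C(C)(C)C)C1=O
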